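Its constants are invented; the result is computed.

Read the flask at 40 h by asking what the gas has paid for by then.

    electrophile + nucleophile ⇌ acid set free + product (K1 = 8.1, k1 = 630 M⁻¹ h⁻¹)
    nucleophile + acid set free ⇌ protonated nucleophile, settled at all times (K2 = 9.8 × 10⁵ M⁻¹)
    acid set free + free base ⇌ salt of the base, settled at all times (K3 = 69.5 M⁻¹)
    gas ⇌ nucleophile, rate k4*(csat - [nucleophile]) (k4 = 0.336 h⁻¹, csat = 2.4 mM)
    electrophile ⇌ dormant form (K5 = 2.81, k5 = 0.0899 h⁻¹)

electrophile 0.020 M; free base 0.0160 M; gas 2.4 mM (held); time 40 h

- at the start none of nucleophile is dissolved
- what has gone from electrophile into another species counts as reacted, even if it can come back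
- run time (flask): 40 h

* part of the electrophile that has reacted at 40 h
* share of the unused nucleophile that is free and not bound as protonated nucleophile, at 40 h

Nucleophile enters through the gas transfer, at 8.06 × 10⁻⁴ M h⁻¹ while [nucleophile] is far below csat. With the electrophile as charged, dissolved nucleophile meets it with a half-life of 0.055 h, far shorter than the 2.06 h of the transfer, so at the start the transfer is the rate-limiting step.

Each product sets free one acid. Suppose that acid takes a second nucleophile: step 1 then runs at 4.03 × 10⁻⁴ M h⁻¹, which needs [nucleophile] near 3.20 × 10⁻⁵ M at the charged electrophile. There, K2[nucleophile] is 31.4, far more than the 1.1 of K3[free base], so the supposition holds and one product costs two nucleophiles.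

The feed time, twice the electrophile charge over the full transfer rate, is 49.6 h. Time over feed time gives the product as a share of the charge for as long as the transfer stays rate-limiting at its full rate; carried through to 40 h on that assumption, this flask reaches 80.6 %.

The remaining electrophile also turns into dormant form and back, with a relaxation half-life of 5.69 h, while step 1 keeps drawing on it, so this pair need not stand at balance. As a rough figure of my own, I still split the remaining 19.4 % by K5, which leaves 5.08 % as electrophile and puts c near 94.9 %. The feed time is longer than the run, so this reckoning gives no figure for fr.

The forecast is higher on c: 99.1 % (98.3 % to 99.6 %), with fr at 9 % (6 % to 13 %). Its ground is that the feed is “enough to exhaust free electrophile by about 30 h”.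

The simulation gives c = 98.4 % and fr = 7.45 %, both inside the forecast's ranges, and c stands 3.5 percentage points above my figure. In this flask at 40.0 h, dormant form over electrophile reads 20.1, more than the 2.81 of the balance I used.

This flask reads 66.2 % product against the 80.6 % of the feed time, with [nucleophile] at 44.3 % of csat. Now charge 0.034 M of electrophile in the neighbour flask. Its feed time is 84.3 h, which gives 47.4 % as product and, by the same rough split, c near 86.2 %. The neighbour flask reads 45.1 % product, with [nucleophile] at 2.40 × 10⁻⁴ M, and c = 91.5 %.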